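## The problem

Target 22 is a 2,3-dihydrobenzofuran: a benzene ring fused through C3a/C7a to the five-membered O1–C2–C3 ring. It carries an acetyl group at C5, a hydrogen-bonded phenol at C6, an isopropenyl group at C2 and, on the C3 oxygen, the ester of (2Z)-2-(acetoxymethyl)but-2-enoic acid.

C2 and C3 are the only stereocentres, both S and cis to each other. No third centre exists to relay from, so one of them needs an external chiral controller; the ring fusion can then fix the other.

The C3–O bond is benzylic, ortho to O1 and para to the C6 oxygen, and C2–H stands anti to it. Acid (ionisation) or base (elimination) would therefore turn the core into an aromatic benzofuran.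

The side chain is the less stable, angelate-type alkene isomer and carries an allylic acetate. It can isomerise to the E form or suffer SN2′ attack by nucleophilic amines, and the isopropenyl group rules out hydrogenolysis and strong electrophiles. The ester must therefore go on late without nucleophilic catalysts, and the last deprotections must be close to neutral.

The enabling feature is the unit HO–C3–C2(OAr)–C(CH3)=CH2. This is a homoallylic alcohol whose C2–C3 bond joins a benzylic carbinol carbon to an aryloxy carbon, the retron of a [2,3]-Wittig shift of an allyl benzyl ether. Because O1 ties C2 to the arene that also carries C3, that ether is cyclic: the eight-membered 2,6-benzodioxocine 10, in which the two carbons face each other across the ring.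

## Retrosynthesis

**Unmasking (22 ⇐ 21 ⇐ 20).** The C6 O–Si bond and the dioxolane at C5 are cut last. The phenol is carried as a triisopropylsilyl ether because it can be removed by buffered fluoride without touching the benzylic ester; the acetyl group is carried as a dioxolane because it must survive an alkyllithium. The ketal is hydrolysed first, so that the arene is already deactivated by the acetyl group when the phenol is set free. The forward steps need only mild acid and HF·pyridine.

**Ester C3–O bond (20 ⇐ 12 + 18).** Cutting the acyl–oxygen bond separates the sensitive Z side chain 18 from the core and keeps it out of every basic step. Forming the ester at oxygen leaves C3 untouched, unlike a displacement at C3. The forward reaction must acylate a hindered benzylic alcohol without a nucleophilic amine, which a mixed anhydride (19) in toluene allows.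

**C2–C3 bond (12 ⇐ 10, through 11).** This is the strategic cut. Breaking C2–C3 and re-joining the C3 oxygen to the terminal carbon of the isopropenyl group converts the dihydrofuran into the achiral eight-membered enol ether 10. Neighbouring cuts (O1–C2 or C3–C3a) would demand an acyclic precursor in which both stereocentres are made separately. Here one deprotonation is asked to form the ring, the C–C bond, both stereocentres and the isopropenyl group, with the cis relationship dictated by the ring. The forward step needs a chiral base that selects one benzylic proton and a substrate in which no other C–H competes.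

**Enol ether and ring C–O bonds (10 ⇐ 9 ⇐ 8 ⇐ 6 + 7).** The ring enol ether is traced to the exocyclic alkene 9 by a base-mediated double-bond shift toward the more acidic aryloxy-methylene group; the ring forces the Z geometry. The two ether bonds of 9 are cut to the salicyl alcohol 6 and the symmetrical dichloride 7. Making them in two stages (phenol first with carbonate, then the alkoxide at high dilution) keeps the medium-ring closure intramolecular.

**Arene substituents (6 ⇐ 5 ⇐ 3 ⇐ 2 ⇐ 1).** The benzylic alcohol comes from the aldehyde of 5. The masked acetyl group comes from the aryl bromide 3 through the 1-ethoxyvinyl arene 4, which is ketalised while the chelated aldehyde still protects the benzylic position from acid. The bromide and the silyl ether come from 2,4-dihydroxybenzaldehyde 1, whose substitution pattern directs both reactions. Installing the ketal this early also gives an aldehyde (5) from which a conventional route to 12 can branch.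

**Side chain (18 ⇐ 17 ⇐ 16 ⇐ 14 ⇐ 13, through 15).** The Cα–CH2 bond is cut to formaldehyde and the α-metallated enoate 15, which arises by syn addition of Al–H across but-2-ynoate 14. Syn addition places methyl and ester on the same side, the Z geometry that equilibrating routes (Morita–Baylis–Hillman chemistry) do not give. The tert-butyl ester lets the acid be released by acid without touching the acetate.

## Roads not taken

**Alternative 1:** Pyranone–alkyne Diels–Alder benzannulation. The cut runs through the benzene ring: the 6-alkoxy-2-pyranone A1 carries the two stereocentres in an alkyne tether, and heating would add the alkyne across C6 and C3 of the pyranone, lose carbon dioxide and deliver the arene and the dihydrofuran ring of A2 together.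
- Merits: the substitution pattern of the arene is fixed by the tether, and C2 and C3 come from acyclic chemistry with established asymmetric methods. In certainty of absolute configuration this road is better than the chosen one.
- Weak points: A1 is an acyl ketene acetal of a secondary alcohol and hard to make by O-alkylation of an ambident pyranone. Its C5=C6–O–C–C(CH3)=CH2 array is an allyl vinyl ether, so a Claisen shift competes with the cycloaddition on heating. The unactivated terminal alkyne is a poor partner for an acetyl-substituted pyranone.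
- Comparison: the stereocentres cost several separate steps before the key event. The chosen plan sets against this a purchased arene and a single step that makes the ring, the bond and both centres from an achiral precursor.

**Alternative 2:** Chroman-to-dihydrobenzofuran contraction. The cut is the O1–C2 bond: activation of the C3 hydroxyl of the cis-chromandiol monoester A3 as a triflate would make O1 migrate from the gem-dimethyl carbon to C3 with inversion, and the tertiary cation would lose a methyl proton to give A4.
- Merits: A3 would come from an enantioselective oxidation of a benzopyran C3=C4 double bond, a well-established reaction class, and the ester is installed on a robust chroman. In reliability of enantiocontrol this road is ahead.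
- Weak points: the migrating oxygen is para to the acetyl group and therefore a weak neighbouring group. The cation can also lose the ring proton or be captured by triflate. The hindered C3 hydroxyl next to the gem-dimethyl carbon must be triflated in the presence of the Z-enoate and its allylic acetate. A cis-diol monoester of the required configuration takes several steps.
- Comparison: the chosen plan avoids cationic intermediates on a molecule that already carries the sensitive ester and forms the isopropenyl group directly. It pays with an unproven enantioselective step.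

**Alternative 3:** Phenol and epoxy-aldehyde (3+2) annulation. The cuts are C3–C3a and O1–C2: the metal phenoxide of A5 would add through its ortho carbon to the aldehyde of A6, and the phenol oxygen would then open the epoxide at the adjacent carbon with inversion to give A7.
- Merits: it is the most convergent of the four, and the absolute configuration comes from a small epoxide made by established asymmetric epoxidation. In step count to the bicyclic core it could be shorter than the chosen route.
- Weak points: A5 has two ortho positions; the facial selectivity of the open aldol step decides cis against trans and is not enforced by any ring; the epoxide can open at the tertiary carbon in a 6-endo sense; A7 still needs regioselective dehydration of a tertiary alcohol next to an ionisable benzylic carbinol.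
- Comparison: the chosen plan sets the cis relationship through a bicyclic transition state and delivers the isopropenyl group at the right oxidation level. It concedes that its precursor takes more steps to assemble.

Key step: step 8

Assumption: the sense of induction of the lithium–bis(oxazoline) complex on this new ring system cannot be derived with certainty; the route is written for the ligand antipode that gives the (2S,3S)-alcohol.

## Route

Step 1
Reactants: 1 2,4-dihydroxybenzaldehyde
Product: 2 5-bromo-2,4-dihydroxybenzaldehyde
Conditions: Br2, AcOH, rt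
Reagents that add atoms: bromine, BrBr
Why: Electrophilic aromatic bromination; C5 is para to the 2-hydroxyl and ortho to the 4-hydroxyl and less hindered than C3 between the two oxygens.

Step 2
Reactants: 2 5-bromo-2,4-dihydroxybenzaldehyde
Product: 3 5-bromo-2-hydroxy-4-[(triisopropylsilyl)oxy]benzaldehyde
Conditions: i-Pr3SiCl, imidazole, CH2Cl2, 0 °C to rt
Reagents that add atoms: chlorotri(propan-2-yl)silane, CC(C)[Si](Cl)(C(C)C)C(C)C
Why: Selective silylation; the 2-hydroxyl is locked in a hydrogen bond to the aldehyde, so only the 4-hydroxyl reacts.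

Step 3
Reactants: 3 5-bromo-2-hydroxy-4-[(triisopropylsilyl)oxy]benzaldehyde
Product: 5 2-hydroxy-5-(2-methyl-1,3-dioxolan-2-yl)-4-[(triisopropylsilyl)oxy]benzaldehyde, via enol ether 4 (not isolated)
Conditions: Pd(PPh3)4, tributyl(1-ethoxyethenyl)stannane, toluene, 100 °C; then ethylene glycol, PPTS (cat.), 4 Å sieves, 0 °C to rt
Reagents that add atoms: tributyl(1-ethoxyethenyl)stannane, CCCC[Sn](CCCC)(CCCC)C(=C)OCC; ethane-1,2-diol, OCCO
Why: Stille coupling gives the 1-ethoxyvinyl arene 4, and mild acid adds the diol to this electron-rich enol ether with loss of ethanol, as in acetonide formation from 2-methoxypropene. The chelated, conjugated aldehyde should not acetalise without water removal.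

Step 4
Reactants: 5 2-hydroxy-5-(2-methyl-1,3-dioxolan-2-yl)-4-[(triisopropylsilyl)oxy]benzaldehyde
Product: 6 2-(hydroxymethyl)-4-(2-methyl-1,3-dioxolan-2-yl)-5-[(triisopropylsilyl)oxy]phenol
Conditions: NaBH4, THF–EtOH, 0 °C; pH 7 work-up
Reagents that add atoms: none
Why: Borohydride reduction of the aldehyde; ketal and aryl silyl ether are inert, and neutral work-up avoids quinone methide formation from the salicyl alcohol.

Step 5
Reactants: 6 2-(hydroxymethyl)-4-(2-methyl-1,3-dioxolan-2-yl)-5-[(triisopropylsilyl)oxy]phenol; 7 3-chloro-2-(chloromethyl)prop-1-ene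
Product: 8 [2-{[2-(chloromethyl)prop-2-en-1-yl]oxy}-5-(2-methyl-1,3-dioxolan-2-yl)-4-[(triisopropylsilyl)oxy]phenyl]methanol
Conditions: K2CO3, 7 (excess), MeCN, 60 °C
Reagents that add atoms: none
Why: Williamson ether synthesis; carbonate deprotonates only the phenol, and the excess of the symmetrical dichloride suppresses double substitution.

Step 6
Reactants: 8 [2-{[2-(chloromethyl)prop-2-en-1-yl]oxy}-5-(2-methyl-1,3-dioxolan-2-yl)-4-[(triisopropylsilyl)oxy]phenyl]methanol
Product: 9 4-methylidene-9-(2-methyl-1,3-dioxolan-2-yl)-8-[(triisopropylsilyl)oxy]-4,5-dihydro-1H,3H-2,6-benzodioxocine (eight-membered ring: benzylic CH2–O–CH2–C(=CH2)–CH2–O–aryl)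
Conditions: NaH, n-Bu4NI (cat.), THF (0.005 M), 0 to 45 °C
Reagents that add atoms: none
Why: Intramolecular Williamson etherification at an allylic chloride under high dilution; the arene and the sp2 carbon pre-organise the chain, and SN2 and SN2′ attack give the same product.

Step 7
Reactants: 9 4-methylidene-9-(2-methyl-1,3-dioxolan-2-yl)-8-[(triisopropylsilyl)oxy]-4,5-dihydro-1H,3H-2,6-benzodioxocine
Product: 10 (Z)-4-methyl-9-(2-methyl-1,3-dioxolan-2-yl)-8-[(triisopropylsilyl)oxy]-1H,3H-2,6-benzodioxocine (ring C4=C5 enol ether, C5 bonded to the aryl oxygen)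
Conditions: t-BuOK (0.3 equiv), dry DMSO, rt
Reagents that add atoms: none
Why: Base-mediated allyl-to-propenyl ether isomerisation; the aryloxy-methylene protons are more acidic than the alkoxy-methylene protons, so the double bond should move toward the aryl oxygen. The ring allows only the Z enol ether, and catalytic base in dry solvent spares the hindered silyl ether.

Step 8
Reactants: 10 (Z)-4-methyl-9-(2-methyl-1,3-dioxolan-2-yl)-8-[(triisopropylsilyl)oxy]-1H,3H-2,6-benzodioxocine
Product: 12 (2S,3S)-5-(2-methyl-1,3-dioxolan-2-yl)-2-(prop-1-en-2-yl)-6-[(triisopropylsilyl)oxy]-2,3-dihydro-1-benzofuran-3-ol (cis), via benzylic organolithium 11 (not isolated)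
Conditions: t-BuLi, 2,2'-(pentane-3,3-diyl)bis(4-isopropyl-4,5-dihydro-1,3-oxazole) (C2-symmetric, enantiomer chosen for (2S,3S)-12), hexane–Et2O, −78 to −40 °C; then aq. NH4Cl
Reagents that add atoms: none
Why: Proposed new method: the ligand-bound tert-butyllithium removes one of the enantiotopic benzylic protons at C1 of 10 (activated by the arene and by O2) to give 11, whose carbanion adds across the ring to C5, the aryloxy-bearing enol-ether carbon, while the allylic C3–O2 bond breaks and the C3=C4 double bond of the isopropenyl group forms, a concerted [2,3]-sigmatropic (Wittig) shift through a five-membered envelope. The closest known reaction types are ring-contracting [2,3]-Wittig rearrangements of macrocyclic allylic ethers and the bis(oxazoline)–alkyllithium enantioselective [2,3]-Wittig rearrangement of acyclic allyl benzyl ethers; new here are the eight-to-five contraction and the oxygen substituent on the attacked carbon. The dihydrofuran ring closes in a transannular 5-exo-trig mode (C1 onto C5, the C4=C5 bond exocyclic to the new ring), and the aryloxy group should help because it places the larger LUMO coefficient of the enol ether on C5 and withdraws inductively. C3 of 12 (benzofuran numbering) takes its absolute configuration from the chiral lithium–bis(oxazoline) complex, by selection between the enantiotopic protons or between the rapidly inverting epimers of 11. C2 is set relative to C3 because the two five-membered rings of the transition state share the forming bond and can only be cis-fused, and the Z enol ether is locked in the ring, so hydroxyl and isopropenyl emerge cis. Site selectivity should follow from acidity and low temperature: the benzylic C–H is the most acidic, an anion at the allylic C3 would be opposed by the enol-ether oxygen, and C7–H is shielded by the bulky, weakly coordinating triisopropylsilyl ether. A [1,2]-shift through a radical pair is disfavoured at −78 °C because the reacting termini are already held within bonding distance. The dioxolane and the silyl ether are inert to the base.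

Step 9
Reactants: 13 but-2-ynoic acid
Product: 14 tert-butyl but-2-ynoate
Conditions: tert-butyl 2,2,2-trichloroacetimidate, BF3·OEt2 (cat.), CH2Cl2–cyclohexane, rt
Reagents that add atoms: tert-butyl 2,2,2-trichloroacetimidate, CC(C)(C)OC(=N)C(Cl)(Cl)Cl
Why: Acid-catalysed tert-butylation of a carboxylic acid by the trichloroacetimidate; mild enough for the conjugated alkyne.

Step 10
Reactants: 14 tert-butyl but-2-ynoate
Product: 16 tert-butyl (2Z)-2-(hydroxymethyl)but-2-enoate, via vinylalane 15 (not isolated)
Conditions: i-Bu2AlH, N-methylmorpholine N-oxide, THF, 0 °C; then CH2O (gas, from paraformaldehyde), 0 °C to rt; aq. potassium sodium tartrate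
Reagents that add atoms: formaldehyde, C=O
Why: Conjugate syn-hydroalumination of the ynoate (vinylalumination) puts H on C3 and Al on C2 on the same side, and the α-alumino enoate 15 adds to formaldehyde with retention, so methyl and ester end up cis (Z). The bulky tert-butyl ester resists 1,2-reduction.

Step 11
Reactants: 16 tert-butyl (2Z)-2-(hydroxymethyl)but-2-enoate
Product: 17 tert-butyl (2Z)-2-(acetoxymethyl)but-2-enoate
Conditions: Ac2O, pyridine, CH2Cl2, 0 °C to rt
Reagents that add atoms: acetic anhydride, CC(=O)OC(C)=O
Why: O-Acetylation of a primary allylic alcohol; pyridine alone is used, because a more nucleophilic amine could attack the product in an SN2′ sense.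

Step 12
Reactants: 17 tert-butyl (2Z)-2-(acetoxymethyl)but-2-enoate
Product: 18 (2Z)-2-(acetoxymethyl)but-2-enoic acid
Conditions: CF3CO2H, CH2Cl2, 0 °C to rt
Reagents that add atoms: none
Why: Acidolysis of the tert-butyl ester with loss of isobutene; acetate and alkene geometry are stable to brief treatment with trifluoroacetic acid.

Step 13
Reactants: 12 (2S,3S)-5-(2-methyl-1,3-dioxolan-2-yl)-2-(prop-1-en-2-yl)-6-[(triisopropylsilyl)oxy]-2,3-dihydro-1-benzofuran-3-ol; 18 (2Z)-2-(acetoxymethyl)but-2-enoic acid
Product: 20 (2S,3S)-5-(2-methyl-1,3-dioxolan-2-yl)-2-(prop-1-en-2-yl)-6-[(triisopropylsilyl)oxy]-2,3-dihydro-1-benzofuran-3-yl (2Z)-2-(acetoxymethyl)but-2-enoate, via mixed anhydride 19 (not isolated)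
Conditions: 2,4,6-Cl3C6H2COCl, Et3N, toluene, rt; then 12, toluene, 60 °C
Reagents that add atoms: none
Why: Yamaguchi esterification without 4-(dimethylamino)pyridine, the protocol used for angelate esters; the alcohol attacks the less hindered carbonyl of 19. The absence of a nucleophilic amine protects the Z geometry and the allylic acetate, and acylation at oxygen leaves C3 untouched.

Step 14
Reactants: 20 (2S,3S)-5-(2-methyl-1,3-dioxolan-2-yl)-2-(prop-1-en-2-yl)-6-[(triisopropylsilyl)oxy]-2,3-dihydro-1-benzofuran-3-yl (2Z)-2-(acetoxymethyl)but-2-enoate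
Product: 21 (2S,3S)-5-acetyl-2-(prop-1-en-2-yl)-6-[(triisopropylsilyl)oxy]-2,3-dihydro-1-benzofuran-3-yl (2Z)-2-(acetoxymethyl)but-2-enoate
Conditions: PPTS, acetone–H2O (10:1), rt
Reagents that add atoms: water, O
Why: Mild acid hydrolysis of a ketal whose oxocarbenium ion is stabilised by two ring oxygens and therefore opens quickly; the acetyl group then deactivates the benzylic ester toward ionisation.

Step 15
Reactants: 21 (2S,3S)-5-acetyl-2-(prop-1-en-2-yl)-6-[(triisopropylsilyl)oxy]-2,3-dihydro-1-benzofuran-3-yl (2Z)-2-(acetoxymethyl)but-2-enoate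
Product: 22 (2S,3S)-5-acetyl-6-hydroxy-2-(prop-1-en-2-yl)-2,3-dihydro-1-benzofuran-3-yl (2Z)-2-(acetoxymethyl)but-2-enoate (target)
Conditions: HF·pyridine, pyridine, THF, 0 °C
Reagents that add atoms: none
Why: Fluoride cleavage of an aryl silyl ether activated by the ortho acetyl group; the buffered, weakly acidic medium forms no free phenoxide and should leave the esters and the alkene geometry alone.

## Compound list

1 | 2,4-dihydroxybenzaldehyde | O=Cc1ccc(O)cc1O | starting material
2 | 5-bromo-2,4-dihydroxybenzaldehyde | O=Cc1cc(Br)c(O)cc1O | intermediate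
3 | 5-bromo-2-hydroxy-4-[(triisopropylsilyl)oxy]benzaldehyde | O=Cc1cc(Br)c(O[Si](C(C)C)(C(C)C)C(C)C)cc1O | intermediate
4 | 5-(1-ethoxyethenyl)-2-hydroxy-4-[(triisopropylsilyl)oxy]benzaldehyde | C=C(OCC)c1cc(C=O)c(O)cc1O[Si](C(C)C)(C(C)C)C(C)C | intermediate (not isolated)
5 | 2-hydroxy-5-(2-methyl-1,3-dioxolan-2-yl)-4-[(triisopropylsilyl)oxy]benzaldehyde | CC1(OCCO1)c2cc(C=O)c(O)cc2O[Si](C(C)C)(C(C)C)C(C)C | intermediate
6 | 2-(hydroxymethyl)-4-(2-methyl-1,3-dioxolan-2-yl)-5-[(triisopropylsilyl)oxy]phenol | CC1(OCCO1)c2cc(CO)c(O)cc2O[Si](C(C)C)(C(C)C)C(C)C | intermediate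
7 | 3-chloro-2-(chloromethyl)prop-1-ene | C=C(CCl)CCl | starting material
8 | [2-{[2-(chloromethyl)prop-2-en-1-yl]oxy}-5-(2-methyl-1,3-dioxolan-2-yl)-4-[(triisopropylsilyl)oxy]phenyl]methanol | CC1(OCCO1)c2cc(CO)c(OCC(=C)CCl)cc2O[Si](C(C)C)(C(C)C)C(C)C | intermediate
9 | 4-methylidene-9-(2-methyl-1,3-dioxolan-2-yl)-8-[(triisopropylsilyl)oxy]-4,5-dihydro-1H,3H-2,6-benzodioxocine | C=C1COCc2cc(C3(C)OCCO3)c(O[Si](C(C)C)(C(C)C)C(C)C)cc2OC1 | intermediate
10 | (Z)-4-methyl-9-(2-methyl-1,3-dioxolan-2-yl)-8-[(triisopropylsilyl)oxy]-1H,3H-2,6-benzodioxocine | C/C1=C/Oc2cc(O[Si](C(C)C)(C(C)C)C(C)C)c(C3(C)OCCO3)cc2COC1 | intermediate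
11 | 1-lithio derivative of 10 (ligand-bound α-alkoxybenzyllithium, configuration at the lithiated carbon labile) | C/C1=C/Oc2cc(O[Si](C(C)C)(C(C)C)C(C)C)c(C3(C)OCCO3)cc2C([Li])OC1 | intermediate (not isolated)
12 | (2S,3S)-5-(2-methyl-1,3-dioxolan-2-yl)-2-(prop-1-en-2-yl)-6-[(triisopropylsilyl)oxy]-2,3-dihydro-1-benzofuran-3-ol | C=C(C)[C@@H]1Oc2cc(O[Si](C(C)C)(C(C)C)C(C)C)c(C3(C)OCCO3)cc2[C@@H]1O | intermediate
13 | but-2-ynoic acid | CC#CC(=O)O | starting material
14 | tert-butyl but-2-ynoate | CC#CC(=O)OC(C)(C)C | intermediate
15 | tert-butyl (2E)-2-(diisobutylalumanyl)but-2-enoate (methyl cis to the ester) | C/C=C(\C(=O)OC(C)(C)C)[Al](CC(C)C)CC(C)C | intermediate (not isolated)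
16 | tert-butyl (2Z)-2-(hydroxymethyl)but-2-enoate | C/C=C(/CO)C(=O)OC(C)(C)C | intermediate
17 | tert-butyl (2Z)-2-(acetoxymethyl)but-2-enoate | C/C=C(/COC(C)=O)C(=O)OC(C)(C)C | intermediate
18 | (2Z)-2-(acetoxymethyl)but-2-enoic acid | C/C=C(/COC(C)=O)C(=O)O | intermediate
19 | (2Z)-2-(acetoxymethyl)but-2-enoic 2,4,6-trichlorobenzoic anhydride | C/C=C(/COC(C)=O)C(=O)OC(=O)c1c(Cl)cc(Cl)cc1Cl | intermediate (not isolated)
20 | (2S,3S)-5-(2-methyl-1,3-dioxolan-2-yl)-2-(prop-1-en-2-yl)-6-[(triisopropylsilyl)oxy]-2,3-dihydro-1-benzofuran-3-yl (2Z)-2-(acetoxymethyl)but-2-enoate | C=C(C)[C@@H]1Oc2cc(O[Si](C(C)C)(C(C)C)C(C)C)c(C3(C)OCCO3)cc2[C@@H]1OC(=O)/C(=C\C)COC(C)=O | intermediate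
21 | (2S,3S)-5-acetyl-2-(prop-1-en-2-yl)-6-[(triisopropylsilyl)oxy]-2,3-dihydro-1-benzofuran-3-yl (2Z)-2-(acetoxymethyl)but-2-enoate | C=C(C)[C@@H]1Oc2cc(O[Si](C(C)C)(C(C)C)C(C)C)c(C(C)=O)cc2[C@@H]1OC(=O)/C(=C\C)COC(C)=O | intermediate
22 | (2S,3S)-5-acetyl-6-hydroxy-2-(prop-1-en-2-yl)-2,3-dihydro-1-benzofuran-3-yl (2Z)-2-(acetoxymethyl)but-2-enoate | C=C(C)[C@@H]1Oc2cc(O)c(C(C)=O)cc2[C@@H]1OC(=O)/C(=C\C)COC(C)=O | target

## Step count and least certain steps

Total step count: 15. Longest linear sequence: 11 steps (steps 1–8 and 13–15); the side-chain branch (steps 9–12) has 4 steps.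

**Step 8 (key step, new method).** Most likely failures are poor discrimination by the ligand between the two benzylic protons (low enantiomeric purity), lithiation at the vinylic or aromatic C–H instead of the benzylic one, and a competing [1,2]-shift if the transannular geometry is less favourable than assumed.
Fallback with known chemistry, leaving the route at aldehyde 5 and returning at 12: O-alkylation of the phenol of 5 with chloroacetone (K2CO3, acetone) would give 5-(2-methyl-1,3-dioxolan-2-yl)-2-(2-oxopropoxy)-4-[(triisopropylsilyl)oxy]benzaldehyde F1. A proline-catalysed intramolecular aldol reaction (5-enolexo, enamine catalysis, a known route to cis-2-acyl-2,3-dihydrobenzofuran-3-ols; proline antipode chosen for the 3S carbinol) would close the ring to 1-[(2R,3S)-3-hydroxy-5-(2-methyl-1,3-dioxolan-2-yl)-6-[(triisopropylsilyl)oxy]-2,3-dihydro-1-benzofuran-2-yl]ethan-1-one F2. Silylation (Et3SiCl, imidazole) would give 1-[(2R,3S)-5-(2-methyl-1,3-dioxolan-2-yl)-3-[(triethylsilyl)oxy]-6-[(triisopropylsilyl)oxy]-2,3-dihydro-1-benzofuran-2-yl]ethan-1-one F3. Non-basic methylenation of the acetyl group with the Tebbe reagent Cp2Ti(μ-CH2)(μ-Cl)AlMe2 would give triethyl{[(2S,3S)-5-(2-methyl-1,3-dioxolan-2-yl)-2-(prop-1-en-2-yl)-6-[(triisopropylsilyl)oxy]-2,3-dihydro-1-benzofuran-3-yl]oxy}silane F4. Selective removal of the alkyl triethylsilyl ether (HF·pyridine, pyridine, THF, 0 °C) would give 12. This bypasses steps 4–8.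

**Step 7 (isomerisation).** Most likely failure is cleavage of the aryl silyl ether by the alkoxide in DMSO, followed by migration of the double bond toward the benzylic-ether side on prolonged exposure.
Fallback from 9 to 10 that removes the protecting group before the base step: fluoride (n-Bu4NF, THF, 0 °C) would give 4-methylidene-9-(2-methyl-1,3-dioxolan-2-yl)-4,5-dihydro-1H,3H-2,6-benzodioxocin-8-ol F5. Isomerisation of its potassium phenoxide with excess t-BuOK in DMSO would give (Z)-4-methyl-9-(2-methyl-1,3-dioxolan-2-yl)-1H,3H-2,6-benzodioxocin-8-ol F6. Re-silylation (i-Pr3SiCl, imidazole) would return to 10.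

**Step 6 (eight-membered ring closure).** Most likely failure is intermolecular etherification (dimer and oligomer formation) outrunning the medium-ring closure.
Fallback from 6 to 10 that forms the ring by olefin metathesis and needs no isomerisation: Chan–Lam O-vinylation of the phenol of 6 (Cu(OAc)2, pyridine, 2,4,6-trivinylcyclotriboroxane–pyridine complex, CH2Cl2, air) would give [2-(ethenyloxy)-5-(2-methyl-1,3-dioxolan-2-yl)-4-[(triisopropylsilyl)oxy]phenyl]methanol F7. Alkylation of the benzylic alcohol (NaH, 3-chloro-2-methylprop-1-ene, THF) would give 2-[4-(ethenyloxy)-5-{[(2-methylprop-2-en-1-yl)oxy]methyl}-2-[(triisopropylsilyl)oxy]phenyl]-2-methyl-1,3-dioxolane F8. Ring-closing metathesis with the second-generation Grubbs catalyst (toluene, high dilution) would give 10 with loss of ethene; the ring again enforces the Z enol ether. This bypasses steps 5–7.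

**Step 10 (hydroalumination and formaldehyde trapping).** Most likely failure is loss of alkene geometry through an aluminium allenolate before the aldehyde is captured, or 1,2-reduction of the ester.
Fallback from 14 to 16: syn-hydrostannation of 14 (n-Bu3SnH, Pd(PPh3)4, THF) would give tert-butyl (2E)-2-(tributylstannyl)but-2-enoate F9. Iododestannylation (I2, CH2Cl2, 0 °C, retention) would give tert-butyl (2E)-2-iodobut-2-enoate F10. Stille coupling with (tributylstannyl)methanol (Pd(PPh3)4, dioxane, 80 °C) would give 16.

**Step 13 (esterification).** Most likely failure is slow acylation of the hindered alcohol, so that prolonged heating with amine salts causes Z-to-E isomerisation of the enoate or elimination across C2–C3.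
Fallback from 12 and 18 to 20 by acylating the metal alkoxide at low temperature: dehydration of 18 with dicyclohexylcarbodiimide would give (2Z)-2-(acetoxymethyl)but-2-enoic anhydride F11. The lithium alkoxide of 12 (LiN(SiMe3)2, THF, −78 °C) would be acylated by F11 at −78 to −40 °C to give 20, without amine or heat.

## Further compounds

F1 | step 8 | 5-(2-methyl-1,3-dioxolan-2-yl)-2-(2-oxopropoxy)-4-[(triisopropylsilyl)oxy]benzaldehyde | CC(=O)COc1cc(O[Si](C(C)C)(C(C)C)C(C)C)c(C2(C)OCCO2)cc1C=O
F2 | step 8 | 1-[(2R,3S)-3-hydroxy-5-(2-methyl-1,3-dioxolan-2-yl)-6-[(triisopropylsilyl)oxy]-2,3-dihydro-1-benzofuran-2-yl]ethan-1-one | CC(=O)[C@@H]1Oc2cc(O[Si](C(C)C)(C(C)C)C(C)C)c(C3(C)OCCO3)cc2[C@@H]1O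
F3 | step 8 | 1-[(2R,3S)-5-(2-methyl-1,3-dioxolan-2-yl)-3-[(triethylsilyl)oxy]-6-[(triisopropylsilyl)oxy]-2,3-dihydro-1-benzofuran-2-yl]ethan-1-one | CC(=O)[C@@H]1Oc2cc(O[Si](C(C)C)(C(C)C)C(C)C)c(C3(C)OCCO3)cc2[C@@H]1O[Si](CC)(CC)CC
F4 | step 8 | triethyl{[(2S,3S)-5-(2-methyl-1,3-dioxolan-2-yl)-2-(prop-1-en-2-yl)-6-[(triisopropylsilyl)oxy]-2,3-dihydro-1-benzofuran-3-yl]oxy}silane | C=C(C)[C@@H]1Oc2cc(O[Si](C(C)C)(C(C)C)C(C)C)c(C3(C)OCCO3)cc2[C@@H]1O[Si](CC)(CC)CC
F5 | step 7 | 4-methylidene-9-(2-methyl-1,3-dioxolan-2-yl)-4,5-dihydro-1H,3H-2,6-benzodioxocin-8-ol | C=C1COCc2cc(C3(C)OCCO3)c(O)cc2OC1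
F6 | step 7 | (Z)-4-methyl-9-(2-methyl-1,3-dioxolan-2-yl)-1H,3H-2,6-benzodioxocin-8-ol | C/C1=C/Oc2cc(O)c(C3(C)OCCO3)cc2COC1
F7 | step 6 | [2-(ethenyloxy)-5-(2-methyl-1,3-dioxolan-2-yl)-4-[(triisopropylsilyl)oxy]phenyl]methanol | C=COc1cc(O[Si](C(C)C)(C(C)C)C(C)C)c(C2(C)OCCO2)cc1CO
F8 | step 6 | 2-[4-(ethenyloxy)-5-{[(2-methylprop-2-en-1-yl)oxy]methyl}-2-[(triisopropylsilyl)oxy]phenyl]-2-methyl-1,3-dioxolane | C=COc1cc(O[Si](C(C)C)(C(C)C)C(C)C)c(C2(C)OCCO2)cc1COCC(C)=C
F9 | step 10 | tert-butyl (2E)-2-(tributylstannyl)but-2-enoate | C/C=C(\C(=O)OC(C)(C)C)[Sn](CCCC)(CCCC)CCCC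
F10 | step 10 | tert-butyl (2E)-2-iodobut-2-enoate | C/C=C(\C(=O)OC(C)(C)C)I
F11 | step 13 | (2Z)-2-(acetoxymethyl)but-2-enoic anhydride | C/C=C(/COC(C)=O)C(=O)OC(=O)/C(=C\C)COC(C)=O
A1 | alternative 1 | 3-acetyl-6-{[(3S,4S)-4-[(tert-butyldimethylsilyl)oxy]-2-methylhex-1-en-5-yn-3-yl]oxy}-4-hydroxy-2H-pyran-2-one | C=C(C)[C@H](OC1=CC(O)=C(C(C)=O)C(=O)O1)[C@@H](O[Si](C)(C)C(C)(C)C)C#C
A2 | alternative 1 | 1-[(2S,3S)-3-[(tert-butyldimethylsilyl)oxy]-6-hydroxy-2-(prop-1-en-2-yl)-2,3-dihydro-1-benzofuran-5-yl]ethan-1-one | C=C(C)[C@@H]1Oc2cc(O)c(C(C)=O)cc2[C@@H]1O[Si](C)(C)C(C)(C)C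
A3 | alternative 2 | (3S,4S)-6-acetyl-7-[(tert-butyldimethylsilyl)oxy]-3-hydroxy-2,2-dimethyl-3,4-dihydro-2H-1-benzopyran-4-yl (2Z)-2-(acetoxymethyl)but-2-enoate | CC1(C)Oc2cc(O[Si](C)(C)C(C)(C)C)c(C(C)=O)cc2[C@H](OC(=O)/C(=C\C)COC(C)=O)[C@@H]1O
A4 | alternative 2 | (2S,3S)-5-acetyl-6-[(tert-butyldimethylsilyl)oxy]-2-(prop-1-en-2-yl)-2,3-dihydro-1-benzofuran-3-yl (2Z)-2-(acetoxymethyl)but-2-enoate | C=C(C)[C@@H]1Oc2cc(O[Si](C)(C)C(C)(C)C)c(C(C)=O)cc2[C@@H]1OC(=O)/C(=C\C)COC(C)=O
A5 | alternative 3 | 3-[(tert-butyldimethylsilyl)oxy]-4-(2-methyl-1,3-dioxolan-2-yl)phenol | Oc1ccc(C2(C)OCCO2)c(O[Si](C)(C)C(C)(C)C)c1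
A6 | alternative 3 | (2R)-3,3-dimethyloxirane-2-carbaldehyde | CC1(C)O[C@H]1C=O
A7 | alternative 3 | (2R,3S)-6-[(tert-butyldimethylsilyl)oxy]-2-(2-hydroxypropan-2-yl)-5-(2-methyl-1,3-dioxolan-2-yl)-2,3-dihydro-1-benzofuran-3-ol | CC(C)(O)[C@@H]1Oc2cc(O[Si](C)(C)C(C)(C)C)c(C3(C)OCCO3)cc2[C@@H]1O
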